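**Retrosynthetic overview**
- Target ⇐ acetylation, enoate reduction, CH2OH → CO2H and C3 deoxygenation of a bicyclic 3β,18-diol ester.
- Key step: one cationic cascade on an acyclic (2S,3S)-epoxy alcohol closes ring A (C4–C5 bond), then ring B (C9–C10 bond), and ends at a (Z)-allylsilane to give the 8(17)-alkene.
- The epoxide carries the future carboxyl carbon as the E-placed CH2OH, which becomes the equatorial 4α substituent; the epoxide oxygen fixes the absolute fold.
- Epoxy alcohol ⇐ Sharpless epoxidation of a C20 tetraene ⇐ three-component carbocupration (C13 enynol + Me3SiCH2Cu + C8 iodo-enoate).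
- Enynol ⇐ geranyl bromide + silylpropyne, then SeO2 ω-hydroxylation; iodo-enoate ⇐ 4-bromobut-1-yne by carboalumination.

Assumption: labdane numbering is used (carbon C18 = the 4α carbon that becomes CO2H, trans to the 10β methyl; C19 = 4β methyl; C20 = 10β methyl), and the three starting materials are taken as catalogue chemicals.

**Step 1**
Reactants: 1 geranyl bromide; 2 1-(trimethylsilyl)propyne
Product: 5 (5E)-6,10-dimethylundeca-5,9-dien-1-yne, via lithiated silylpropyne 3 (not isolated), via silyl enyne 4 (not isolated)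
Conditions: 2, n-BuLi, THF, −78 to −20 °C; then 1, −78 °C to rt; then MeOH, K2CO3 (cat.), rt
Reagents that add atoms: none
Why: The propargylic anion of the silylpropyne alkylates the primary allylic bromide at carbon (SN2, E alkene untouched) and K2CO3/MeOH then removes the alkynyl silyl group (propargylation followed by protodesilylation).

**Step 2**
Reactants: 5 (5E)-6,10-dimethylundeca-5,9-dien-1-yne
Product: 6 (2E,6E)-2,6-dimethylundeca-2,6-dien-10-yn-1-ol
Conditions: SeO2 (0.3 equiv), t-BuOOH, salicylic acid (cat.), CH2Cl2, 0 °C to rt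
Reagents that add atoms: selenium dioxide O=[Se]=O; tert-butyl hydroperoxide CC(C)(C)OO
Why: Sharpless SeO2/t-BuOOH allylic oxidation (ene reaction then 2,3-sigmatropic shift) attacks the most electron-rich terminal trisubstituted alkene and hydroxylates the methyl trans to the chain, giving the (E)-allylic alcohol whose CH2OH later becomes the equatorial 4α carbon.

**Step 3**
Reactants: 7 4-bromobut-1-yne
Product: 9 ethyl (2E)-5-bromo-3-methylpent-2-enoate, via alkenylalane 8 (not isolated)
Conditions: Me3Al, Cp2ZrCl2 (0.2 equiv), CH2Cl2, 0 °C to rt; then ClCO2Et, 0 °C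
Reagents that add atoms: trimethylaluminium C[Al](C)C; ethyl chloroformate CCOC(=O)Cl
Why: Negishi zirconium-catalysed carboalumination adds CH3 and Al syn across the alkyne with methyl on the internal carbon, and the chloroformate acylates the alkenyl–Al bond with retention, so the ester is trans to the chain (the 13E geometry of the target).

**Step 4**
Reactants: 9 ethyl (2E)-5-bromo-3-methylpent-2-enoate
Product: 10 ethyl (2E)-5-iodo-3-methylpent-2-enoate
Conditions: NaI, acetone, reflux
Reagents that add atoms: sodium iodide [Na+].[I-]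
Why: Finkelstein exchange (SN2 at the primary carbon, NaBr precipitates) gives the more reactive iodide without touching the enoate.

**Step 5**
Reactants: 6 (2E,6E)-2,6-dimethylundeca-2,6-dien-10-yn-1-ol; 10 ethyl (2E)-5-iodo-3-methylpent-2-enoate
Product: 12 ethyl (2E,6Z,10E,14E)-16-hydroxy-3,11,15-trimethyl-7-[(trimethylsilyl)methyl]hexadeca-2,6,10,14-tetraenoate, via alkenylcopper 11 (not isolated)
Conditions: 6, EtMgBr (1.0 equiv), Et2O, −30 °C; Me3SiCH2MgCl + CuBr·SMe2 (1:1), Et2O/Me2S, −25 to 0 °C; then 10, P(OEt)3, DMPU, −20 °C to rt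
Reagents that add atoms: (trimethylsilyl)methylmagnesium chloride C[Si](C)(C)C[Mg]Cl
Why: Normant carbocupration adds Me3SiCH2 and Cu syn across the terminal alkyne (silylmethyl to the internal carbon) and the alkenylcopper is alkylated by the primary iodide with retention, so CH2SiMe3 ends cis to the new chain, i.e. the (Z)-allylsilane in which C7 and C11 are trans.

**Step 6**
Reactants: 12 the tetraenol ester
Product: 13 ethyl (2E,6Z,10E)-13-[(2S,3S)-3-(hydroxymethyl)-3-methyloxiran-2-yl]-3,11-dimethyl-7-[(trimethylsilyl)methyl]trideca-2,6,10-trienoate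
Conditions: Ti(Oi-Pr)4 (10 mol %), L-(+)-diethyl tartrate (12 mol %), t-BuOOH, 4 Å molecular sieves, CH2Cl2, −20 °C
Reagents that add atoms: tert-butyl hydroperoxide CC(C)(C)OO
Why: Sharpless asymmetric epoxidation is directed by the only free allylic hydroxyl (allylsilane, internal alkene and enoate are untouched) and L-(+)-tartrate delivers oxygen to the face that gives the (2S,3S)-epoxy alcohol (C3 S, C4 S), the control element for the whole cascade.

**Step 7**
Reactants: 13 the (2S,3S)-epoxy alcohol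
Product: 14 ethyl (3S,4R,5R,9S,10R)-3,18-dihydroxylabda-8(17),13E-dien-15-oate
Conditions: MeAlCl2 (3 equiv), CH2Cl2, −78 °C; then Et3N, MeOH/H2O
Reagents that add atoms: none
Why: Proposed new method: the aluminium alkoxide formed from the free C18 hydroxyl and MeAlCl2 holds and activates the epoxide, the tertiary C4–O bond ionises with backside attack by the C5=C10 alkene through a chair–chair array (ring A, then ring B), and the (Z)-allylsilane ends the cascade by loss of silicon to give only the 8(17)-exocyclic alkene; the equatorial C3–O of the (3S)-epoxide fixes the fold (3β-OH, 5α-H, 10β-CH3, 9β side chain), the E-placed CH2OH becomes the equatorial 4α group and the Z-placed methyl the axial 4β group by antiperiplanar addition; closest known reaction type is the Lewis-acid epoxide-initiated, allylsilane-terminated cation–olefin polycyclisation, here run with an unprotected hydroxymethyl group on the epoxide.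

**Step 8**
Reactants: 14 the 3β,18-diol ester
Product: 15 cyclic 3,18-thionocarbonate of 14 (1,3-dioxane-2-thione fused at C3–C4; 3S,4R,5R,9S,10R)
Conditions: 1,1'-thiocarbonyldiimidazole, DMAP (cat.), toluene, 80 °C
Reagents that add atoms: 1,1'-thiocarbonyldiimidazole S=C(n1ccnc1)n1ccnc1
Why: The equatorial 3β-OH and the equatorial 4α-CH2OH form a syn 1,3-diol that closes to a chair-like six-membered cyclic thionocarbonate on thiocarbonyl transfer (thiocarbonylation).

**Step 9**
Reactants: 15 the cyclic thionocarbonate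
Product: 17 ethyl (4R,5R,9S,10R)-18-hydroxylabda-8(17),13E-dien-15-oate, via stannyl thiolcarbonate 16 (not isolated)
Conditions: Bu3SnH (slow addition), AIBN (cat.), toluene, 110 °C; then K2CO3, EtOH/H2O, rt
Reagents that add atoms: none
Why: Barton radical deoxygenation of a cyclic thionocarbonate: the stannyl radical adds to sulfur and β-scission cleaves the C3–O bond (secondary radical) rather than the primary neopentyl C18–O bond, hydrogen transfer gives the C3 methylene and mild base releases the C18 alcohol, with no stereocenter involved.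

**Step 10**
Reactants: 17 the C18 alcohol
Product: 19 (4R,5R,9S,10R)-15-ethoxy-15-oxolabda-8(17),13E-dien-18-oic acid, via neopentyl aldehyde 18 (not isolated)
Conditions: TEMPO (10 mol %), PhI(OAc)2, CH2Cl2, rt; then NaClO2, NaH2PO4, 2-methylbut-2-ene, t-BuOH/H2O, rt
Reagents that add atoms: sodium chlorite [Na+].[O-]Cl=O
Why: Oxoammonium (TEMPO) oxidation takes the neopentyl primary alcohol to the aldehyde and Pinnick chlorite oxidation with an alkene scavenger completes the acid without touching the alkenes or the quaternary C4 centre.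

**Step 11**
Reactants: 19 the C18 acid C15 ethyl ester
Product: 20 (4R,5R,9S,10R)-15-hydroxylabda-8(17),13E-dien-18-oic acid
Conditions: i-Bu2AlH (4 equiv), CH2Cl2, −78 °C; KNaC4H4O6 (aq)
Reagents that add atoms: none
Why: Excess i-Bu2AlH first forms the inert hindered aluminium carboxylate and then reduces the conjugated ester by 1,2-addition to the (E)-allylic alcohol (ester reduction with retention of alkene geometry).

**Step 12**
Reactants: 20 the hydroxy acid
Product: 21 (4R,5R,9S,10R)-15-acetoxylabda-8(17),13E-dien-18-oic acid (target)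
Conditions: Ac2O, pyridine, DMAP (cat.), CH2Cl2, 0 °C; then NaHCO3 (aq)
Reagents that add atoms: acetic anhydride CC(=O)OC(C)=O
Why: DMAP-catalysed acetylation of the unhindered primary allylic alcohol; the hindered tertiary acid at most forms a mixed anhydride that the bicarbonate work-up hydrolyses.

**Compound list**
1 | geranyl bromide, (2E)-1-bromo-3,7-dimethylocta-2,6-diene | BrC/C=C(C)/CCC=C(C)C | starting material
2 | 1-(trimethylsilyl)propyne | CC#C[Si](C)(C)C | starting material
3 | [3-(trimethylsilyl)prop-2-yn-1-yl]lithium | [Li]CC#C[Si](C)(C)C | intermediate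
4 | trimethyl[(5E)-6,10-dimethylundeca-5,9-dien-1-yn-1-yl]silane | C[Si](C)(C)C#CCC/C=C(C)/CCC=C(C)C | intermediate
5 | (5E)-6,10-dimethylundeca-5,9-dien-1-yne | C#CCC/C=C(C)/CCC=C(C)C | intermediate
6 | (2E,6E)-2,6-dimethylundeca-2,6-dien-10-yn-1-ol | C#CCC/C=C(C)/CC/C=C(C)/CO | intermediate
7 | 4-bromobut-1-yne | C#CCCBr | starting material
8 | [(1E)-4-bromo-2-methylbut-1-en-1-yl]dimethylalane | C[Al](C)/C=C(C)/CCBr | intermediate
9 | ethyl (2E)-5-bromo-3-methylpent-2-enoate | CCOC(=O)/C=C(C)/CCBr | intermediate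
10 | ethyl (2E)-5-iodo-3-methylpent-2-enoate | CCOC(=O)/C=C(C)/CCI | intermediate
11 | [(1Z,5E,9E)-11-hydroxy-6,10-dimethyl-2-[(trimethylsilyl)methyl]undeca-1,5,9-trien-1-yl]copper (drawn as the free alcohol; present as its magnesium alkoxide) | [Cu]/C=C(C[Si](C)(C)C)/CC/C=C(C)/CC/C=C(C)/CO | intermediate
12 | ethyl (2E,6Z,10E,14E)-16-hydroxy-3,11,15-trimethyl-7-[(trimethylsilyl)methyl]hexadeca-2,6,10,14-tetraenoate | CCOC(=O)/C=C(C)/CC/C=C(C[Si](C)(C)C)/CC/C=C(C)/CC/C=C(C)/CO | intermediate
13 | ethyl (2E,6Z,10E)-13-[(2S,3S)-3-(hydroxymethyl)-3-methyloxiran-2-yl]-3,11-dimethyl-7-[(trimethylsilyl)methyl]trideca-2,6,10-trienoate | CCOC(=O)/C=C(C)/CC/C=C(C[Si](C)(C)C)/CC/C=C(C)/CC[C@@H]1O[C@@]1(C)CO | intermediate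
14 | ethyl (3S,4R,5R,9S,10R)-3,18-dihydroxylabda-8(17),13E-dien-15-oate (3β-OH, 4α-CH2OH, 4β-CH3, 5α-H, 9β side chain, 10β-CH3) | C=C1CC[C@@H]2[C@](C)(CC[C@H](O)[C@@]2(C)CO)[C@H]1CC/C(C)=C/C(=O)OCC | intermediate
15 | cyclic 3,18-thionocarbonate of 14 (3S,4R,5R,9S,10R) | C=C1CC[C@@H]2[C@](C)(CC[C@@H]3OC(=S)OC[C@@]23C)[C@H]1CC/C(C)=C/C(=O)OCC | intermediate
16 | ethyl (4R,5R,9S,10R)-18-{[(tributylstannyl)sulfanyl]carbonyloxy}labda-8(17),13E-dien-15-oate | C=C1CC[C@@H]2[C@](C)(CCC[C@@]2(C)COC(=O)S[Sn](CCCC)(CCCC)CCCC)[C@H]1CC/C(C)=C/C(=O)OCC | intermediate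
17 | ethyl (4R,5R,9S,10R)-18-hydroxylabda-8(17),13E-dien-15-oate | C=C1CC[C@@H]2[C@](C)(CCC[C@@]2(C)CO)[C@H]1CC/C(C)=C/C(=O)OCC | intermediate
18 | ethyl (4R,5R,9S,10R)-18-oxolabda-8(17),13E-dien-15-oate | C=C1CC[C@@H]2[C@](C)(CCC[C@@]2(C)C=O)[C@H]1CC/C(C)=C/C(=O)OCC | intermediate
19 | (4R,5R,9S,10R)-15-ethoxy-15-oxolabda-8(17),13E-dien-18-oic acid | C=C1CC[C@@H]2[C@](C)(CCC[C@@]2(C)C(=O)O)[C@H]1CC/C(C)=C/C(=O)OCC | intermediate
20 | (4R,5R,9S,10R)-15-hydroxylabda-8(17),13E-dien-18-oic acid | C=C1CC[C@@H]2[C@](C)(CCC[C@@]2(C)C(=O)O)[C@H]1CC/C(C)=C/CO | intermediate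
21 | (4R,5R,9S,10R)-15-acetoxylabda-8(17),13E-dien-18-oic acid; (1R,4aR,5S,8aR)-5-[(3E)-5-acetoxy-3-methylpent-3-en-1-yl]-1,4a-dimethyl-6-methylidenedecahydronaphthalene-1-carboxylic acid | C=C1CC[C@@H]2[C@](C)(CCC[C@@]2(C)C(=O)O)[C@H]1CC/C(C)=C/COC(C)=O | target

**Step count and risks**
Total: 12 steps. Longest linear sequence: 10 steps (1, 2, 5, 6, 7, 8, 9, 10, 11, 12 from geranyl bromide); steps 3 and 4 make the side-chain iodide.

Most likely to fail, first: step 5. The alkenylcopper 11 may alkylate slowly with the unactivated iodide 10, which can also lose HI. The fallback sets out from 6 and 10 and comes back at 12. Compound 6 is carbocuprated as before and the alkenylcopper 11 is quenched with iodine to give (2E,6E,10Z)-11-iodo-2,6-dimethyl-10-[(trimethylsilyl)methyl]undeca-2,6,10-trien-1-ol F1. Iodide 10 is treated with Zn dust and LiCl in THF to give ethyl (2E)-5-(iodozincio)-3-methylpent-2-enoate F2. Negishi cross-coupling of the two with PdCl2(dppf) in THF gives 12 with retention of the alkene geometry.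

Second: step 7. The free hydroxyl may divert the epoxide opening (attack at C3 to a five-membered ring) or stall ionisation. The fallback sets out from 13 and comes back at 14. Compound 13 is silylated (t-BuMe2SiCl, imidazole) to ethyl (2E,6Z,10E)-13-[(2S,3S)-3-{[(tert-butyldimethylsilyl)oxy]methyl}-3-methyloxiran-2-yl]-3,11-dimethyl-7-[(trimethylsilyl)methyl]trideca-2,6,10-trienoate F3. The non-chelating ether is cyclised with MeAlCl2 at −78 °C to ethyl (3S,4R,5R,9S,10R)-18-[(tert-butyldimethylsilyl)oxy]-3-hydroxylabda-8(17),13E-dien-15-oate F4, and Bu4NF then gives 14.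

Third: step 9. The thionocarbonate may fragment at the wrong C–O bond, or the stannyl radical may add to the alkenes. The fallback sets out from 14 and comes back at 17. The primary hydroxyl of 14 is silylated selectively (t-BuPh2SiCl, imidazole) to ethyl (3S,4R,5R,9S,10R)-18-[(tert-butyldiphenylsilyl)oxy]-3-hydroxylabda-8(17),13E-dien-15-oate F5. The C3 hydroxyl is converted with PhOC(S)Cl, pyridine and DMAP into ethyl (3S,4R,5R,9S,10R)-18-[(tert-butyldiphenylsilyl)oxy]-3-[(phenoxycarbonothioyl)oxy]labda-8(17),13E-dien-15-oate F6. Barton–McCombie reduction (Bu3SnH, AIBN) gives ethyl (4R,5R,9S,10R)-18-[(tert-butyldiphenylsilyl)oxy]labda-8(17),13E-dien-15-oate F7, and Bu4NF then gives 17.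

**Further compounds**
F1 | step 5 | (2E,6E,10Z)-11-iodo-2,6-dimethyl-10-[(trimethylsilyl)methyl]undeca-2,6,10-trien-1-ol | I/C=C(C[Si](C)(C)C)/CC/C=C(C)/CC/C=C(C)/CO
F2 | step 5 | ethyl (2E)-5-(iodozincio)-3-methylpent-2-enoate | CCOC(=O)/C=C(C)/CC[Zn]I
F3 | step 7 | ethyl (2E,6Z,10E)-13-[(2S,3S)-3-{[(tert-butyldimethylsilyl)oxy]methyl}-3-methyloxiran-2-yl]-3,11-dimethyl-7-[(trimethylsilyl)methyl]trideca-2,6,10-trienoate | CCOC(=O)/C=C(C)/CC/C=C(C[Si](C)(C)C)/CC/C=C(C)/CC[C@@H]1O[C@@]1(C)CO[Si](C)(C)C(C)(C)C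
F4 | step 7 | ethyl (3S,4R,5R,9S,10R)-18-[(tert-butyldimethylsilyl)oxy]-3-hydroxylabda-8(17),13E-dien-15-oate | C=C1CC[C@@H]2[C@](C)(CC[C@H](O)[C@@]2(C)CO[Si](C)(C)C(C)(C)C)[C@H]1CC/C(C)=C/C(=O)OCC
F5 | step 9 | ethyl (3S,4R,5R,9S,10R)-18-[(tert-butyldiphenylsilyl)oxy]-3-hydroxylabda-8(17),13E-dien-15-oate | C=C1CC[C@@H]2[C@](C)(CC[C@H](O)[C@@]2(C)CO[Si](c3ccccc3)(c3ccccc3)C(C)(C)C)[C@H]1CC/C(C)=C/C(=O)OCC
F6 | step 9 | ethyl (3S,4R,5R,9S,10R)-18-[(tert-butyldiphenylsilyl)oxy]-3-[(phenoxycarbonothioyl)oxy]labda-8(17),13E-dien-15-oate | C=C1CC[C@@H]2[C@](C)(CC[C@H](OC(=S)Oc3ccccc3)[C@@]2(C)CO[Si](c3ccccc3)(c3ccccc3)C(C)(C)C)[C@H]1CC/C(C)=C/C(=O)OCC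
F7 | step 9 | ethyl (4R,5R,9S,10R)-18-[(tert-butyldiphenylsilyl)oxy]labda-8(17),13E-dien-15-oate | C=C1CC[C@@H]2[C@](C)(CCC[C@@]2(C)CO[Si](c3ccccc3)(c3ccccc3)C(C)(C)C)[C@H]1CC/C(C)=C/C(=O)OCC
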